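**Retrosynthetic overview**
- The target comes from its 5,7,3'-tri-O-benzyl ether by neutral hydrogenolysis, so no acid or base touches the molecule once C3 is set.
- Ring C is closed last, at C3–C4. The ring A formyl carbon, turned into an acyl anion by a chiral carbene, adds 1,6 to a ring B para-quinone methide. The exocyclic carbon of that methide becomes (3S)-C3.
- The quinone methide is released in the flask by fluoride from a 4'-O-silyl benzylic acetate. That acetate is made by joining the ring A phenol to the CH2 of a ring B aryl oxirane (O1–C2 bond).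
- One Shi epoxidation of a vinyl/prenyl arene makes both oxiranes. It sets the (R)-dimethyloxirane; the aryl oxirane centre is erased later.
- Rings A and B are bought. Order of ring formation: the oxiranes in step 4, then ring C in step 6.

Assumption: the (5aR,10bS) catalyst in step 6 is taken to give (3S) by analogy with carbene-catalysed chromanone closures; if the first run gives (3R), the equally available (5aS,10bR) antipode is used and nothing else changes.

**Step 1**
Reactants: 1 2,4,6-trihydroxybenzaldehyde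
Product: 2 2,4-bis(benzyloxy)-6-hydroxybenzaldehyde
Conditions: BnBr (2.05 equiv), K2CO3 (2.1 equiv), DMF, 0 °C to rt
Reagents that add atoms: benzyl bromide BrCc1ccccc1
Why: Williamson etherification, in which the hydroxyl left hydrogen-bonded to the formyl group is the least nucleophilic, so two equivalents stop at the bis-ether; no stereocentre.

**Step 2**
Reactants: 3 3-(benzyloxy)-4-hydroxybenzaldehyde
Product: 4 3-(benzyloxy)-4-hydroxy-5-(3-methylbut-2-en-1-yl)benzaldehyde
Conditions: prenyl bromide (1.1 equiv), KOH (1.05 equiv), H2O, rt, 16 h; chromatography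
Reagents that add atoms: 1-bromo-3-methylbut-2-ene CC(C)=CCBr
Why: Phenolate C-alkylation, because in water the solvated oxygen is shielded and the soft allylic bromide is taken in part by the only free ortho carbon (C5), in modest yield with the O-prenyl ether as a separable by-product; no stereocentre.

**Step 3**
Reactants: 4 3-(benzyloxy)-4-hydroxy-5-(3-methylbut-2-en-1-yl)benzaldehyde
Product: 6 [2-(benzyloxy)-4-ethenyl-6-(3-methylbut-2-en-1-yl)phenoxy]tri(propan-2-yl)silane, via potassium vinylphenolate 5 (not isolated)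
Conditions: Ph3PCH3Br (2.4 equiv), KOtBu (2.3 equiv), THF, 0 °C to rt; then iPr3SiCl (2.5 equiv), DMAP (cat.), rt
Reagents that add atoms: methyltriphenylphosphonium bromide C[P+](c1ccccc1)(c1ccccc1)c1ccccc1.[Br-]; chlorotri(propan-2-yl)silane CC(C)[Si](Cl)(C(C)C)C(C)C
Why: Wittig methylenation with excess ylide tolerates the phenol as its potassium salt, which is silylated in the same flask so the polymerisation-prone vinylphenol is never handled; no stereocentre.

**Step 4**
Reactants: 6 [2-(benzyloxy)-4-ethenyl-6-(3-methylbut-2-en-1-yl)phenoxy]tri(propan-2-yl)silane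
Product: 8 {2-(benzyloxy)-6-[((2R)-3,3-dimethyloxiran-2-yl)methyl]-4-(oxiran-2-yl)phenoxy}tri(propan-2-yl)silane (both epimers at the aryl oxirane carbon), via prenyl monoepoxide 7 (not isolated)
Conditions: D-fructose-derived Shi ketone (0.6 equiv), Oxone (3 equiv), K2CO3, Bu4NHSO4 (cat.), MeCN/CH2(OMe)2, aq. Na2B4O7/Na2EDTA buffer (pH 10.5), 0 °C; Et3N-washed silica
Reagents that add atoms: potassium peroxymonosulfate (active part of Oxone) [K+].[O-]S(=O)(=O)OO
Why: Shi asymmetric epoxidation, in which the dioxirane of the D-fructose ketone meets the trisubstituted prenyl alkene through the spiro transition state on the face that gives the (R)-oxirane, while the vinyl group is epoxidised unselectively, which is harmless because that carbon becomes planar in step 6.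

**Step 5**
Reactants: 8 the bis-epoxide of step 4; 2 2,4-bis(benzyloxy)-6-hydroxybenzaldehyde
Product: 10 1-{3-(benzyloxy)-5-[((2R)-3,3-dimethyloxiran-2-yl)methyl]-4-[tri(propan-2-yl)silyloxy]phenyl}-2-[3,5-bis(benzyloxy)-2-formylphenoxy]ethyl acetate (both epimers at the acetoxy carbon), via secondary benzylic alcohol 9 (not isolated)
Conditions: 2 (1.2 equiv), Cs2CO3 (0.2 equiv), DMF, 70 °C; then Ac2O, Et3N, DMAP (cat.), 0 °C to rt
Reagents that add atoms: acetic anhydride CC(=O)OC(C)=O
Why: Base-catalysed SN2 opening of the monosubstituted oxirane at its CH2 end by the bulky phenolate of 2, followed by DMAP-catalysed acetylation in the same pot; the trisubstituted oxirane is too hindered to react, the twisted silyloxy group is too weak a donor to favour benzylic attack, and the new carbinol centre is erased in step 6.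

**Step 6**
Reactants: 10 the silyl ether acetate of step 5
Product: 13 (3S)-5,7-bis(benzyloxy)-3-{3-(benzyloxy)-5-[((2R)-3,3-dimethyloxiran-2-yl)methyl]-4-hydroxyphenyl}chroman-4-one, via para-quinone methide aldehyde 11 (not isolated), via Breslow enaminol 12 (not isolated)
Conditions: (5aR,10bS)-2-(pentafluorophenyl)-5a,10b-dihydro-4H,6H-indeno[2,1-b][1,2,4]triazolo[4,3-d][1,4]oxazin-2-ium tetrafluoroborate (20 mol %), iPr2NEt (20 mol %), [Bu4N][Ph3SiF2] (1.05 equiv, slow addition), 4 Å MS, THF, −10 to 0 °C; prompt filtration through silica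
Reagents that add atoms: none
Why: Proposed new method: fluoride removes the silyl group and the phenolate expels acetate (1,6-elimination) to give the lignin-type para-quinone methide 11, whose formyl group the chiral triazolylidene converts into the nucleophilic Breslow enaminol 12 (acyl anion equivalent), and this attacks the electrophilic exocyclic carbon in a 6-exo-trig vinylogous (1,6-) intramolecular Stetter reaction in which the indane wall of the catalyst selects the face leading to (3S), rearomatisation to the phenol makes the addition irreversible, and acetate as the only stoichiometric base spares both C3 and the oxirane; the closest known reactions are the enantioselective intramolecular Stetter synthesis of 3-substituted chroman-4-ones and the carbene-catalysed intermolecular 1,6-addition of aromatic aldehydes to para-quinone methides.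

**Step 7**
Reactants: 13 the tri-O-benzyl isoflavanone of step 6
Product: 14 (3S)-3-{3,4-dihydroxy-5-[((2R)-3,3-dimethyloxiran-2-yl)methyl]phenyl}-5,7-dihydroxychroman-4-one (CNP0197974.1)
Conditions: H2 (1 atm), 10% Pd/C (acid-free), EtOAc, rt, 1–2 h
Reagents that add atoms: none
Why: Heterogeneous hydrogenolysis cleaves the three aryl benzyl ethers under neutral conditions, which leave the non-benzylic trialkyl oxirane, the ortho-hydroxy epoxide pair and the enolisable (3S) centre untouched.

**Compound list**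
1 | 2,4,6-trihydroxybenzaldehyde | O=Cc1c(O)cc(O)cc1O | starting material
2 | 2,4-bis(benzyloxy)-6-hydroxybenzaldehyde | O=Cc1c(O)cc(OCc2ccccc2)cc1OCc1ccccc1 | intermediate
3 | 3-(benzyloxy)-4-hydroxybenzaldehyde | O=Cc1ccc(O)c(OCc2ccccc2)c1 | starting material
4 | 3-(benzyloxy)-4-hydroxy-5-(3-methylbut-2-en-1-yl)benzaldehyde | CC(C)=CCc1cc(C=O)cc(OCc2ccccc2)c1O | intermediate
5 | potassium 2-(benzyloxy)-4-ethenyl-6-(3-methylbut-2-en-1-yl)phenolate | CC(C)=CCc1cc(C=C)cc(OCc2ccccc2)c1[O-].[K+] | intermediate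
6 | [2-(benzyloxy)-4-ethenyl-6-(3-methylbut-2-en-1-yl)phenoxy]tri(propan-2-yl)silane | CC(C)=CCc1cc(C=C)cc(OCc2ccccc2)c1O[Si](C(C)C)(C(C)C)C(C)C | intermediate
7 | {2-(benzyloxy)-6-[((2R)-3,3-dimethyloxiran-2-yl)methyl]-4-ethenylphenoxy}tri(propan-2-yl)silane | CC1(C)O[C@@H]1Cc1cc(C=C)cc(OCc2ccccc2)c1O[Si](C(C)C)(C(C)C)C(C)C | intermediate
8 | {2-(benzyloxy)-6-[((2R)-3,3-dimethyloxiran-2-yl)methyl]-4-(oxiran-2-yl)phenoxy}tri(propan-2-yl)silane, epimers at the aryl oxirane carbon | CC1(C)O[C@@H]1Cc1cc(C2CO2)cc(OCc2ccccc2)c1O[Si](C(C)C)(C(C)C)C(C)C | intermediate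
9 | 2,4-bis(benzyloxy)-6-(2-{3-(benzyloxy)-5-[((2R)-3,3-dimethyloxiran-2-yl)methyl]-4-[tri(propan-2-yl)silyloxy]phenyl}-2-hydroxyethoxy)benzaldehyde, carbinol epimers | CC1(C)O[C@@H]1Cc1cc(C(O)COc2cc(OCc3ccccc3)cc(OCc3ccccc3)c2C=O)cc(OCc2ccccc2)c1O[Si](C(C)C)(C(C)C)C(C)C | intermediate
10 | acetate of 9 | CC1(C)O[C@@H]1Cc1cc(C(COc2cc(OCc3ccccc3)cc(OCc3ccccc3)c2C=O)OC(C)=O)cc(OCc2ccccc2)c1O[Si](C(C)C)(C(C)C)C(C)C | intermediate
11 | 2,4-bis(benzyloxy)-6-(2-{3-(benzyloxy)-5-[((2R)-3,3-dimethyloxiran-2-yl)methyl]-4-oxocyclohexa-2,5-dien-1-ylidene}ethoxy)benzaldehyde, E/Z mixture | CC1(C)O[C@@H]1CC1=CC(=CCOc2cc(OCc3ccccc3)cc(OCc3ccccc3)c2C=O)C=C(OCc2ccccc2)C1=O | intermediate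
12 | Breslow enaminol of 11 with the (5aR,10bS)-triazolylidene | CC1(C)O[C@@H]1CC1=CC(=CCOc2cc(OCc3ccccc3)cc(OCc3ccccc3)c2C(O)=C2N(c3c(F)c(F)c(F)c(F)c3F)N=C3N2[C@H]4c5ccccc5C[C@H]4OC3)C=C(OCc2ccccc2)C1=O | intermediate
13 | (3S)-5,7-bis(benzyloxy)-3-{3-(benzyloxy)-5-[((2R)-3,3-dimethyloxiran-2-yl)methyl]-4-hydroxyphenyl}chroman-4-one | CC1(C)O[C@@H]1Cc1cc([C@H]2COc3cc(OCc4ccccc4)cc(OCc4ccccc4)c3C2=O)cc(OCc2ccccc2)c1O | intermediate
14 | (3S)-3-{3,4-dihydroxy-5-[((2R)-3,3-dimethyloxiran-2-yl)methyl]phenyl}-5,7-dihydroxychroman-4-one | CC1(C)O[C@@H]1Cc1cc([C@H]2COc3cc(O)cc(O)c3C2=O)cc(O)c1O | target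

**Total step count:** 7. **Longest linear sequence:** 6 (3 → 4 → 6 → 8 → 10 → 13 → 14).

**The three steps most likely to fail**

**Step 6.**
- The aldehyde is electron-rich and flanked by two oxygens, so the enaminol may form slowly.
- The carbene may add to the quinone methide and trigger loss of the neighbouring aryloxide.
- The quinone methide may tautomerise to the styryl ether.
- Acetate may erode the ee at C3.

The fallback sets out from 10 and gives up asymmetric induction in the bond formation. The same fluoride release is run with the small achiral carbene from 3-benzyl-5-(2-hydroxyethyl)-4-methylthiazolium chloride and Et3N. This gives the C3-epimeric 5,7-bis(benzyloxy)-3-{3-(benzyloxy)-5-[((2R)-3,3-dimethyloxiran-2-yl)methyl]-4-hydroxyphenyl}chroman-4-one F1. C3 is then set by dynamic kinetic resolution under asymmetric transfer hydrogenation with RuCl[(S,S)-TsDPEN](p-cymene) and HCO2H/Et3N in EtOAc at rt, where C3 epimerises faster than the ketone is reduced. The product is the cis alcohol (3S,4S)-5,7-bis(benzyloxy)-3-{3-(benzyloxy)-5-[((2R)-3,3-dimethyloxiran-2-yl)methyl]-4-hydroxyphenyl}chroman-4-ol F2. Brief oxidation with Dess–Martin periodinane and NaHCO3 at 0 °C brings the route back at 13.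

**Step 5.**
- The phenolate may attack the benzylic carbon instead of the CH2.
- The aryl oxirane may rearrange.
- The silyl group may be lost at 70 °C.

The fallback sets out from 6 and drops the benzylic leaving group in favour of oxidative formation of the quinone methide.
- 9-BBN hydroborates only the vinyl group, and NaBO3 then gives 2-{3-(benzyloxy)-5-(3-methylbut-2-en-1-yl)-4-[tri(propan-2-yl)silyloxy]phenyl}ethanol F3.
- Shi epoxidation as in step 4 gives 2-{3-(benzyloxy)-5-[((2R)-3,3-dimethyloxiran-2-yl)methyl]-4-[tri(propan-2-yl)silyloxy]phenyl}ethanol F4.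
- Mitsunobu coupling with 2 (PPh3, DIAD, THF) gives 2,4-bis(benzyloxy)-6-(2-{3-(benzyloxy)-5-[((2R)-3,3-dimethyloxiran-2-yl)methyl]-4-[tri(propan-2-yl)silyloxy]phenyl}ethoxy)benzaldehyde F5.
- Bu4NF buffered with AcOH frees the phenol 2,4-bis(benzyloxy)-6-(2-{3-(benzyloxy)-5-[((2R)-3,3-dimethyloxiran-2-yl)methyl]-4-hydroxyphenyl}ethoxy)benzaldehyde F6.
- Ag2O in CH2Cl2 dehydrogenates this 4-alkylphenol.
- The filtered solution comes back to the route at 11 and is fed to the carbene of step 6 without fluoride.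

**Step 2.** O-alkylation may dominate and leave little C-prenyl product. The fallback sets out from 3 and reaches the same bond by sigmatropic rearrangement. Pd(PPh3)4-catalysed allylic etherification with tert-butyl 2-methylbut-3-en-2-yl carbonate (THF, 0 °C to rt) gives the tertiary ether 3-(benzyloxy)-4-[(2-methylbut-3-en-2-yl)oxy]benzaldehyde F7. Its aromatic Claisen rearrangement (Eu(fod)3 cat., toluene, 80–110 °C) can only go to C5 and comes back to the route at 4.

**Further compounds**
F1 | step 6 | 5,7-bis(benzyloxy)-3-{3-(benzyloxy)-5-[((2R)-3,3-dimethyloxiran-2-yl)methyl]-4-hydroxyphenyl}chroman-4-one, C3 epimers | CC1(C)O[C@@H]1Cc1cc(C2COc3cc(OCc4ccccc4)cc(OCc4ccccc4)c3C2=O)cc(OCc2ccccc2)c1O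
F2 | step 6 | (3S,4S)-5,7-bis(benzyloxy)-3-{3-(benzyloxy)-5-[((2R)-3,3-dimethyloxiran-2-yl)methyl]-4-hydroxyphenyl}chroman-4-ol | CC1(C)O[C@@H]1Cc1cc([C@H]2COc3cc(OCc4ccccc4)cc(OCc4ccccc4)c3[C@H]2O)cc(OCc2ccccc2)c1O
F3 | step 5 | 2-{3-(benzyloxy)-5-(3-methylbut-2-en-1-yl)-4-[tri(propan-2-yl)silyloxy]phenyl}ethanol | CC(C)=CCc1cc(CCO)cc(OCc2ccccc2)c1O[Si](C(C)C)(C(C)C)C(C)C
F4 | step 5 | 2-{3-(benzyloxy)-5-[((2R)-3,3-dimethyloxiran-2-yl)methyl]-4-[tri(propan-2-yl)silyloxy]phenyl}ethanol | CC1(C)O[C@@H]1Cc1cc(CCO)cc(OCc2ccccc2)c1O[Si](C(C)C)(C(C)C)C(C)C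
F5 | step 5 | 2,4-bis(benzyloxy)-6-(2-{3-(benzyloxy)-5-[((2R)-3,3-dimethyloxiran-2-yl)methyl]-4-[tri(propan-2-yl)silyloxy]phenyl}ethoxy)benzaldehyde | CC1(C)O[C@@H]1Cc1cc(CCOc2cc(OCc3ccccc3)cc(OCc3ccccc3)c2C=O)cc(OCc2ccccc2)c1O[Si](C(C)C)(C(C)C)C(C)C
F6 | step 5 | 2,4-bis(benzyloxy)-6-(2-{3-(benzyloxy)-5-[((2R)-3,3-dimethyloxiran-2-yl)methyl]-4-hydroxyphenyl}ethoxy)benzaldehyde | CC1(C)O[C@@H]1Cc1cc(CCOc2cc(OCc3ccccc3)cc(OCc3ccccc3)c2C=O)cc(OCc2ccccc2)c1O
F7 | step 2 | 3-(benzyloxy)-4-[(2-methylbut-3-en-2-yl)oxy]benzaldehyde | C=CC(C)(C)Oc1ccc(C=O)cc1OCc1ccccc1
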